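A one-step world has one rate constant and one half-life; this flask loses its substrate by steps of different order.

    base + released group ⇌ salt, settled at all times (K1 = 86000 M⁻¹)
    substrate + reagent → target + released group (k2 = 4.3 × 10⁻⁶ M⁻¹ s⁻¹)
    substrate + reagent + released group → target + 2 released group (k3 = 0.0028 M⁻² s⁻¹)
    scavenger + released group → scavenged by-product (k4 = 0.0094 M⁻¹ s⁻¹)
    substrate ⇌ dormant form (K5 = 2.7, k5 = 2.3 × 10⁻⁶ s⁻¹)
    2 substrate → self-condensation product (k6 = 1.4 × 10⁻⁴ M⁻¹ s⁻¹)
    reagent + released group ⇌ idle adduct, settled at all times (K7 = 3000 M⁻¹)

substrate 0.059 M; reagent 0.0767 M; base 1.18 mM; scavenger 0.0590 M; time 4.0 d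

- a species is counted by the substrate in it: one self-condensation product counts as two
- amounts and yields of released group count idle adduct too
- a doubled species enters its step squared and goes two at a time
- what has gone from substrate into another species counts as reacted, even if it can come back
- run time (flask): 4.0 d

- part of the substrate that has reacted at 4.0 d
- share of the unused reagent that is free and not bound as idle adduct, at 4.0 d

**What takes substrate at the start?** Per substrate, self-condensation runs at 1.65 × 10⁻⁵ s⁻¹, dormancy at 2.3 × 10⁻⁶ s⁻¹ and the direct step at 3.30 × 10⁻⁷ s⁻¹, so pairing leads.

**Can the autocatalytic step overtake the direct one?** It needs free released group above 1.54 mM. Even with substrate held at its charge for the whole run, the direct step releases 6.72 mM. Reagent binding at its starting strength would leave about 0.0291 mM of that free, less than the threshold, so I drop the step.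

**Your rate law, then?** With reagent held at its charge, the direct step is pseudo-first-order: dS/dt = −aS − bS·S. Here S is free substrate, a = 2.63 × 10⁻⁶ s⁻¹ adds dormancy to the direct step, and b is twice the self-condensation constant.

**What governs its solution?** The crossover concentration S× = a/b = 9.39 mM, at which first-order and pairwise losses are equal. With C the charge and u = exp(−at), S = Cu/(1 + (C/S×)(1 − u)).

**And at the asked time?** S = 5.01 mM, so c = 91.5 %.

**Where is that weak?** Dormant substrate returns, and my form ignores this, so my c errs high. I reckon no figure for fr.

The forecast gives c = 89.1 % (88 % to 90.2 %) and fr = 98.8 % (98.4 % to 99.1 %). Its ground: “The released group never builds up enough for the autocatalytic step to matter”. Its c stands below mine.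

The simulation gives c = 89.7 % and fr = 98.8 %, both within the forecast's margins.

Stopping the flask at 2.67 d lowers c by 5 points, to less than the forecast's low end. In the flask, substrate stands at 11.8 mM after 2.00 d, above S×, and at 6.07 mM after 4.00 d, below it. In the flask, self-condensation has done half its turnover by 0.402 d, when it still uses substrate 4.2 times as fast as forward dormancy. For the neighbour flask, charged with 0.015 M of substrate, the closed form gives S = 3.09 mM, so c = 79.4 %; the run there reaches 75.9 %.

(The rate constants were drawn at random within sensible limits, and the outcome is calculated.)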